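**Retrosynthetic overview**

1. Selaginellin A (12) is traced back to the tri-O-methyl triarylcarbinol 11; BBr3 cleaves the three methyl ethers and removes water. No ring is built anywhere in the route: all four benzene rings are bought, and the cyclohexadienone (quinone methide) ring is unmasked last from an anisole ring.
2. Carbinol 11 is assembled from three components in one flask: aryne 9, 4-methoxyphenylmagnesium bromide (6) and 4-methoxybenzophenone (7). The Grignard adds to the aryne (biaryl bond), and the aryl-magnesium so formed adds to the ketone (bond from the central ring to the triaryl-substituted carbon).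
3. The aryne precursor, o-fluoro iodide 5, comes from fluorine-directed lithiation/iodination of tolane 3, which comes from Sonogashira coupling of 1 and 2. Fluorine and iodine are traceless activators that leave in the key step.
4. Enabling feature: on the central benzene ring, the carbon bearing the triaryl-substituted carbon lies between the carbon bearing the 4-hydroxyphenyl ring and the carbon bearing the alkynyl sp carbon. The first two are the two ends of an aryne triple bond. The adjacent sp carbon polarises that aryne, so the aryl nucleophile enters at the far end and magnesium ends up on the ring carbon that must carry the triaryl carbon.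

Key step: step 3

Remark on the chemistry: the target has no stereocentre, and its exocyclic C=C is not a stereo-element because the cyclohexadienone ring is symmetric. Carbinol 11 is therefore carried as a racemate, and the three phenolic oxygens are carried as methyl ethers until the last step.

**Route**

Step 1
Reactants: 1 3-fluoro-2-iodotoluene (1-fluoro-2-iodo-3-methylbenzene); 2 4-ethynylanisole
Product: 3 1-fluoro-2-[(4-methoxyphenyl)ethynyl]-3-methylbenzene
Conditions: PdCl2(PPh3)2 (3 mol%), CuI (5 mol%), Et3N, THF, 50 °C
Reagents that add atoms: none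
Why: Sonogashira coupling; the C–I bond of 1 is the only site open to oxidative addition (C–F is inert), and a di-ortho-substituted aryl iodide should still couple with a terminal arylacetylene under Pd/Cu catalysis with mild heating.

Step 2
Reactants: 3 1-fluoro-2-[(4-methoxyphenyl)ethynyl]-3-methylbenzene
Product: 5 2-fluoro-1-iodo-3-[(4-methoxyphenyl)ethynyl]-4-methylbenzene, via aryllithium 4 (not isolated)
Conditions: LiTMP (1.2 equiv, from TMPH and n-BuLi), THF, −78 °C, 45 min; then cannula transfer into I2 (1.5 equiv), THF, −78 °C; aq. Na2S2O3
Reagents that add atoms: iodine, II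
Why: Directed ortho-metalation followed by iodination; fluorine is the strongest acidifying group in 3 and has a single ortho hydrogen, the hindered amide base does not add to the alkyne, aryllithium 4 should be stable to LiF loss at −78 °C, and the inverse quench into iodine should avoid base-induced halogen migration.

Step 3
Reactants: 5 2-fluoro-1-iodo-3-[(4-methoxyphenyl)ethynyl]-4-methylbenzene; 6 4-methoxyphenylmagnesium bromide; 7 4-methoxybenzophenone
Product: 11 (4-methoxyphenyl){4'-methoxy-3-[(4-methoxyphenyl)ethynyl]-4-methylbiphenyl-2-yl}(phenyl)methanol (racemic), via fluoroaryl Grignard 8 (not isolated), via aryne 9 (not isolated), via biaryl Grignard 10 (not isolated)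
Conditions: i-PrMgCl·LiCl (1.05 equiv), THF, −40 °C, 30 min; 6 (3 equiv), −40 → 60 °C; then 7 (4 equiv), LaCl3·2LiCl (30 mol%), 0 °C → rt; H2O (pH 7 buffer) work-up
Reagents that add atoms: none
Why: I/Mg exchange at −40 °C should give the o-fluoroaryl Grignard 8, which on warming loses MgClF to aryne 9; 6 then adds to 9 to give biaryl Grignard 10, and 10 adds to the carbonyl of 7, so that the biaryl bond and the bond from the central ring to the carbinol carbon are both made in one flask from three components. The closest known reaction type is the aryne arylmagnesiation–electrophile trapping sequence (Hart m-terphenyl synthesis and the one-pot preparation of 2-functionalised biaryls from aryl Grignards and arynes generated from o-dihaloarenes), here ended by the ordinary addition of an aryl Grignard to a diaryl ketone. No ring is closed. The carbinol carbon is the only new stereocentre; nothing controls it, 11 should form as a racemate, and the centre is erased in step 4. The step needs regioselective addition to the unsymmetrical aryne: the inductively withdrawing sp carbon of the 3-alkynyl group polarises 9 and leaves the distal aryne carbon the more electrophilic and less hindered one, so the aryl group should enter meta to the alkyne and magnesium should end up between the alkyne and the new aryl ring, as with 3-halo- and 3-arylbenzynes in the Hart reaction. It also needs 6 to outcompete 8 for the aryne, which the threefold excess of the electron-rich, unhindered 6 and the slow release of 9 on warming should secure.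

Step 4
Reactants: 11 (4-methoxyphenyl){4'-methoxy-3-[(4-methoxyphenyl)ethynyl]-4-methylbiphenyl-2-yl}(phenyl)methanol
Product: 12 selaginellin A, 4-[{4'-hydroxy-3-[(4-hydroxyphenyl)ethynyl]-4-methylbiphenyl-2-yl}(phenyl)methylidene]cyclohexa-2,5-dien-1-one
Conditions: BBr3 (8 equiv), CH2Cl2, −78 → 0 °C; then H2O
Reagents that add atoms: none
Why: BBr3 cleavage of aryl methyl ethers, which diaryl alkynes tolerate at low temperature; the carbinol should ionise to a 4-methoxytrityl cation whose oxocarbenium-type O-methyl group is removed by bromide to give the quinone methide directly, while the two other anisoles are cleaved by the usual ArO(Me)·BBr3 pathway and hydrolysed on work-up.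

**Compound list**

1 | 3-fluoro-2-iodotoluene (1-fluoro-2-iodo-3-methylbenzene) | Cc1cccc(F)c1I | starting material
2 | 4-ethynylanisole (1-ethynyl-4-methoxybenzene) | C#Cc1ccc(OC)cc1 | starting material
3 | 1-fluoro-2-[(4-methoxyphenyl)ethynyl]-3-methylbenzene | Cc1cccc(F)c1C#Cc1ccc(OC)cc1 | intermediate
4 | {2-fluoro-3-[(4-methoxyphenyl)ethynyl]-4-methylphenyl}lithium (not isolated) | [Li]c1ccc(C)c(C#Cc2ccc(OC)cc2)c1F | intermediate
5 | 2-fluoro-1-iodo-3-[(4-methoxyphenyl)ethynyl]-4-methylbenzene | Cc1ccc(I)c(F)c1C#Cc1ccc(OC)cc1 | intermediate
6 | 4-methoxyphenylmagnesium bromide (commercial THF solution) | COc1ccc([Mg]Br)cc1 | starting material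
7 | 4-methoxybenzophenone | COc1ccc(C(=O)c2ccccc2)cc1 | starting material
8 | {2-fluoro-3-[(4-methoxyphenyl)ethynyl]-4-methylphenyl}magnesium chloride (not isolated) | Cl[Mg]c1ccc(C)c(C#Cc2ccc(OC)cc2)c1F | intermediate
9 | 3-[(4-methoxyphenyl)ethynyl]-4-methylbenzyne (not isolated) | CC1=C(C#Cc2ccc(OC)cc2)C#CC=C1 | intermediate
10 | {4'-methoxy-3-[(4-methoxyphenyl)ethynyl]-4-methylbiphenyl-2-yl}magnesium bromide (not isolated) | Br[Mg]c1c(-c2ccc(OC)cc2)ccc(C)c1C#Cc1ccc(OC)cc1 | intermediate
11 | (4-methoxyphenyl){4'-methoxy-3-[(4-methoxyphenyl)ethynyl]-4-methylbiphenyl-2-yl}(phenyl)methanol (racemic) | Cc1ccc(-c2ccc(OC)cc2)c(C(O)(c2ccc(OC)cc2)c2ccccc2)c1C#Cc1ccc(OC)cc1 | intermediate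
12 | selaginellin A | Cc1ccc(-c2ccc(O)cc2)c(C(=C2C=CC(=O)C=C2)c2ccccc2)c1C#Cc1ccc(O)cc1 | target

**Step count and risks**

Total step count: 4. Longest linear sequence: 4 steps (1 → 3 → 5 → 11 → 12).

Steps most likely to fail:

Step 3 (key step). What may go wrong: the aryl-magnesium 10, flanked by an aryl ring and an alkyne, may add too slowly to the diaryl ketone, so that electron transfer to the ketone and protonation on work-up take over. Fallback: it sets out from biaryl Grignard 10, generated from 5 exactly as in step 3. Instead of the ketone, iodine (THF, 0 °C) is added, which should give 2-iodo-4'-methoxy-3-[(4-methoxyphenyl)ethynyl]-4-methylbiphenyl F1. Iodine–lithium exchange (n-BuLi, THF, −78 °C) should then give {4'-methoxy-3-[(4-methoxyphenyl)ethynyl]-4-methylbiphenyl-2-yl}lithium F2, a smaller and more nucleophilic aryl-metal of the kind that adds reliably to diaryl ketones. F2 is treated with ketone 7 at −78 °C and worked up with water, which comes back to the route at carbinol 11.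

Step 4. What may go wrong: the long-lived triaryl cation generated from the carbinol by BBr3 may be consumed by Friedel–Crafts closure onto the neighbouring anisyl ring or by attack of the alkyne before all three ethers are cleaved. Fallback: it sets out from 11. Ionic hydrogenation (Et3SiH, TFA, CH2Cl2, −20 °C) should reduce the cation at once to 4'-methoxy-2-[(4-methoxyphenyl)(phenyl)methyl]-3-[(4-methoxyphenyl)ethynyl]-4-methylbiphenyl F3. BBr3 (CH2Cl2, −78 → 0 °C) should then demethylate this substrate, which can no longer ionise, to 4-{[4'-hydroxy-3-[(4-hydroxyphenyl)ethynyl]-4-methylbiphenyl-2-yl](phenyl)methyl}phenol F4. Dehydrogenation of the 4-hydroxytriarylmethane with DDQ (1.05 equiv, CH2Cl2, rt) should give the quinone methide and comes back to the route at 12.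

Step 2. What may go wrong: deprotonation may take place at the methyl group, whose acidity is raised by the ortho alkyne, or aryllithium 4 may lose LiF before it meets iodine. Fallback: it sets out from 1, so that the metalation is done before the alkyne is in place. LDA (THF, −78 °C) should deprotonate ortho to fluorine to give (2-fluoro-3-iodo-4-methylphenyl)lithium F5, which is brominated with 1,2-dibromotetrachloroethane to 1-bromo-2-fluoro-3-iodo-4-methylbenzene F6. Sonogashira coupling of F6 with 2 at room temperature (PdCl2(PPh3)2, CuI, Et3N) should take place at the C–I bond only and give 1-bromo-2-fluoro-3-[(4-methoxyphenyl)ethynyl]-4-methylbenzene F7. Bromine–magnesium exchange of F7 (i-PrMgCl·LiCl, THF, 0 °C) comes back to the route at fluoroaryl Grignard 8 inside step 3.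

**Further compounds**

F1 | step 3 | 2-iodo-4'-methoxy-3-[(4-methoxyphenyl)ethynyl]-4-methylbiphenyl | Cc1ccc(-c2ccc(OC)cc2)c(I)c1C#Cc1ccc(OC)cc1
F2 | step 3 | {4'-methoxy-3-[(4-methoxyphenyl)ethynyl]-4-methylbiphenyl-2-yl}lithium | [Li]c1c(-c2ccc(OC)cc2)ccc(C)c1C#Cc1ccc(OC)cc1
F3 | step 4 | 4'-methoxy-2-[(4-methoxyphenyl)(phenyl)methyl]-3-[(4-methoxyphenyl)ethynyl]-4-methylbiphenyl (racemic) | Cc1ccc(-c2ccc(OC)cc2)c(C(c2ccc(OC)cc2)c2ccccc2)c1C#Cc1ccc(OC)cc1
F4 | step 4 | 4-{[4'-hydroxy-3-[(4-hydroxyphenyl)ethynyl]-4-methylbiphenyl-2-yl](phenyl)methyl}phenol (racemic) | Cc1ccc(-c2ccc(O)cc2)c(C(c2ccc(O)cc2)c2ccccc2)c1C#Cc1ccc(O)cc1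
F5 | step 2 | (2-fluoro-3-iodo-4-methylphenyl)lithium | [Li]c1ccc(C)c(I)c1F
F6 | step 2 | 1-bromo-2-fluoro-3-iodo-4-methylbenzene | Cc1ccc(Br)c(F)c1I
F7 | step 2 | 1-bromo-2-fluoro-3-[(4-methoxyphenyl)ethynyl]-4-methylbenzene | Cc1ccc(Br)c(F)c1C#Cc1ccc(OC)cc1
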